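**Retrosynthetic overview**
1. Target 18 ⇐ 17 (hydrogenolysis of the 7-O-benzyl ether) ⇐ 16 (methylation of the 8-OH); the free 7-OH is carried throughout as the only benzyl ether.
2. Ring A of 16 is opened at C8–C8a. C5, C6, C7 and C8 of ring A each bear oxygen and C8a bears O1, so C5–C8 with their oxygens are taken from the four carbons of a squarate; 16 ⇐ cyclobutenone 13 by thermal ring expansion onto the C6–H of a ready-made 2-aryl-4-pyranone (ring C).
3. 13 ⇐ dibenzyl squarate 9 + 5-iodopyranone 6: iodine–magnesium exchange and 1,2-addition, O-methylation of the carbinol, then methoxide exchange at the single vinylogous-ester carbon, which tells the future C6 (OMe) from C7 (OBn).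
4. 6 ⇐ iodo enone 3 + 3,4-dimethoxybenzoyl chloride 4. The halogen is placed on the acyclic enone before ring C is closed, so it can only end up at pyranone C5; direct halogenation of a 2-aryl-4-pyranone could attack C3, C5 or the veratryl ring.
5. Order of ring formation: veratryl ring (bought) → ring C (step 2) → cyclobutenone from squaric acid (steps 3–6) → ring A (step 7).

Key step: step 7

Assumption: 3 is expected as the (Z)-isomer, but either alkene geometry would cyclise in step 2. Compounds 11–13 are racemic, their single stereocentre is destroyed in step 7, and the target is achiral.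

**Step 1**
Reactants: 1 (E)-4-methoxybut-3-en-2-one
Product: 3 (Z)-3-iodo-4-methoxybut-3-en-2-one, via chloro-iodo adduct 2 (not isolated)
Conditions: ICl, CH2Cl2, −78 °C; then Et3N, −78 → 0 °C
Reagents that add atoms: iodine monochloride, ClI
Why: Electrophilic addition of I–Cl across the enol-ether double bond puts iodine on the nucleophilic α-carbon, and amine-induced E1cB loss of HCl restores the push–pull alkene (halogenation–dehydrohalogenation of a β-alkoxy enone).

**Step 2**
Reactants: 3 (Z)-3-iodo-4-methoxybut-3-en-2-one (2 equiv); 4 3,4-dimethoxybenzoyl chloride (1 equiv)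
Product: 6 2-(3,4-dimethoxyphenyl)-5-iodo-4H-pyran-4-one, via 1,3-diketone 5 (not isolated)
Conditions: LiN(SiMe3)2 (2 equiv), THF, −78 °C; then 4, −78 → 0 °C; aq. NH4Cl; then CF3CO2H (cat.), toluene, rt
Reagents that add atoms: none
Why: Only the methyl group can be deprotonated, the lithium enolate is C-acylated by the aroyl chloride (Claisen-type acylation, the second equivalent of enolate deprotonating the 1,3-diketone), and under acid the enol oxygen displaces methoxide by 6-endo addition–elimination at the β-carbon, which fixes iodine at C5 of the pyranone without any regiochemical choice.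

**Step 3**
Reactants: 7 squaric acid (1 equiv); 8 benzyl alcohol (two equivalents are incorporated; used in excess)
Product: 9 dibenzyl squarate, 3,4-bis(benzyloxy)cyclobut-3-ene-1,2-dione
Conditions: toluene, reflux, Dean–Stark
Reagents that add atoms: benzyl alcohol, OCc1ccccc1
Why: Squaric acid is a strong vinylogous diacid, and each of its two acidic hydroxyls condenses with one molecule of benzyl alcohol under azeotropic removal of the two equivalents of water (twofold Fischer-type esterification) without added catalyst.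

**Step 4**
Reactants: 6 2-(3,4-dimethoxyphenyl)-5-iodo-4H-pyran-4-one; 9 dibenzyl squarate
Product: 11 racemic 2,3-bis(benzyloxy)-4-[6-(3,4-dimethoxyphenyl)-4-oxo-4H-pyran-3-yl]-4-hydroxycyclobut-2-en-1-one, via pyranonylmagnesium chloride 10 (not isolated)
Conditions: iPrMgCl·LiCl (1.05 equiv), THF, −40 °C; then added to 9 (1.2 equiv), THF, −78 → −40 °C; aq. NH4Cl
Reagents that add atoms: none
Why: Iodine–magnesium exchange on the electron-poor α-iodo enone should be fast enough at low temperature to outrun attack of the isopropyl Grignard on the pyranone, and the alkenyl Grignard then adds 1,2 to one of the two equivalent, strained squarate carbonyls (Grignard addition); the new carbinol centre forms as a racemate and is erased in step 7.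

**Step 5**
Reactants: 11 racemic 2,3-bis(benzyloxy)-4-[6-(3,4-dimethoxyphenyl)-4-oxo-4H-pyran-3-yl]-4-hydroxycyclobut-2-en-1-one
Product: 12 racemic 2,3-bis(benzyloxy)-4-[6-(3,4-dimethoxyphenyl)-4-oxo-4H-pyran-3-yl]-4-methoxycyclobut-2-en-1-one
Conditions: MeI (excess), Ag2O, MeCN, rt, dark
Reagents that add atoms: iodomethane, CI
Why: Silver-oxide-promoted Williamson-type methylation etherifies the tertiary alcohol without generating a free alkoxide, which avoids base-triggered opening of the cyclobutenone and later prevents the hydroxyl from trapping the ketene as a furanone.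

**Step 6**
Reactants: 12 racemic 2,3-bis(benzyloxy)-4-[6-(3,4-dimethoxyphenyl)-4-oxo-4H-pyran-3-yl]-4-methoxycyclobut-2-en-1-one
Product: 13 racemic 2-(benzyloxy)-3,4-dimethoxy-4-[6-(3,4-dimethoxyphenyl)-4-oxo-4H-pyran-3-yl]cyclobut-2-en-1-one
Conditions: NaOMe (0.2 equiv), MeOH–THF, −20 → 0 °C; AcOH quench
Reagents that add atoms: methanol, CO
Why: Methoxide adds to C3, the β-carbon of the enone and the only vinylogous-ester position, and benzyl oxide is expelled and regenerates methoxide from the solvent (conjugate addition–elimination, a vinylogous transesterification driven by methanol as solvent), whereas the C2 benzyloxy group sits on the α-carbon and cannot exchange.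

**Step 7**
Reactants: 13 racemic 2-(benzyloxy)-3,4-dimethoxy-4-[6-(3,4-dimethoxyphenyl)-4-oxo-4H-pyran-3-yl]cyclobut-2-en-1-one
Product: 16 7-(benzyloxy)-8-hydroxy-5,6-dimethoxy-2-(3,4-dimethoxyphenyl)-4H-chromen-4-one, via dienylketene 14 (not isolated), via cyclohexadienone 15 (not isolated)
Conditions: toluene (degassed, 0.02 M), 110 °C, Ar
Reagents that add atoms: none
Why: Thermal conrotatory 4π opening of the cyclobutenone C1–C4 bond gives dienylketene 14; the donor methoxy group on C4 rotates outward (torquoselectivity), which turns the pyranonyl group inward and cis to the ketene. A disrotatory 6π electrocyclisation (6-endo closure across the pyranone C5=C6 bond, 2-aryl-4-pyranone numbering) then joins the ketene carbon to the pyranone C6–H, forming the chromone C8–C8a bond and ring A as cyclohexadienone 15, whose transient sp3 centre at C8a disappears on tautomerisation to phenol 16, so no stereocentre remains. The closest known reaction type is the Moore ring expansion of 4-alkenyl- and 4-heteroaryl-4-alkoxycyclobutenones to hydroquinone monoethers, applied here with a 4-pyranone as the alkenyl arm. The step needs C–C closure at a single site and a fixed order of the four oxygen substituents: attachment through pyranone C5 leaves C6–H as the only ring CH next to the cyclobutenone, and the 5-OMe, 6-OMe, 7-OBn, 8-OH pattern is already written into C4, C3, C2 and C1 of 13. The methyl ether on C4 rules out lactonisation of the ketene, and aromatisation makes the sequence irreversible.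

**Step 8**
Reactants: 16 7-(benzyloxy)-8-hydroxy-5,6-dimethoxy-2-(3,4-dimethoxyphenyl)-4H-chromen-4-one
Product: 17 7-(benzyloxy)-5,6,8-trimethoxy-2-(3,4-dimethoxyphenyl)-4H-chromen-4-one
Conditions: MeI, K2CO3, DMF, rt
Reagents that add atoms: iodomethane, CI
Why: Williamson ether synthesis on the only free phenol, which is not hydrogen-bonded to the C4 carbonyl and should alkylate under standard carbonate conditions.

**Step 9**
Reactants: 17 7-(benzyloxy)-5,6,8-trimethoxy-2-(3,4-dimethoxyphenyl)-4H-chromen-4-one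
Product: 18 7-hydroxy-5,6,8-trimethoxy-2-(3,4-dimethoxyphenyl)-4H-chromen-4-one (target)
Conditions: H2 (1 atm), Pd/C (10%), EtOAc–MeOH, rt
Reagents that add atoms: none
Why: Hydrogenolysis of the benzyl aryl ether over palladium on carbon at atmospheric pressure, conditions under which aryl methyl ethers and the flavone enone are normally left untouched.

**Compound list**
1 | (E)-4-methoxybut-3-en-2-one | CC(=O)/C=C/OC | starting material
2 | 4-chloro-3-iodo-4-methoxybutan-2-one (mixture of diastereomers) | CC(=O)C(I)C(Cl)OC | intermediate (not isolated)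
3 | (Z)-3-iodo-4-methoxybut-3-en-2-one | CC(=O)/C(I)=C/OC | intermediate
4 | 3,4-dimethoxybenzoyl chloride | COc1ccc(C(Cl)=O)cc1OC | starting material
5 | (Z)-1-(3,4-dimethoxyphenyl)-4-iodo-5-methoxypent-4-ene-1,3-dione | COc1ccc(C(=O)CC(=O)/C(I)=C/OC)cc1OC | intermediate (not isolated)
6 | 2-(3,4-dimethoxyphenyl)-5-iodo-4H-pyran-4-one | COc1ccc(-c2cc(=O)c(I)co2)cc1OC | intermediate
7 | squaric acid | OC1=C(O)C(=O)C1=O | starting material
8 | benzyl alcohol | OCc1ccccc1 | starting material
9 | dibenzyl squarate, 3,4-bis(benzyloxy)cyclobut-3-ene-1,2-dione | O=C1C(=O)C(OCc2ccccc2)=C1OCc1ccccc1 | intermediate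
10 | [6-(3,4-dimethoxyphenyl)-4-oxo-4H-pyran-3-yl]magnesium chloride (LiCl complex) | COc1ccc(-c2cc(=O)c([Mg]Cl)co2)cc1OC | intermediate (not isolated)
11 | racemic 2,3-bis(benzyloxy)-4-[6-(3,4-dimethoxyphenyl)-4-oxo-4H-pyran-3-yl]-4-hydroxycyclobut-2-en-1-one | O=C1C(OCc2ccccc2)=C(OCc2ccccc2)C1(O)c1coc(-c2ccc(OC)c(OC)c2)cc1=O | intermediate
12 | racemic 2,3-bis(benzyloxy)-4-[6-(3,4-dimethoxyphenyl)-4-oxo-4H-pyran-3-yl]-4-methoxycyclobut-2-en-1-one | O=C1C(OCc2ccccc2)=C(OCc2ccccc2)C1(OC)c1coc(-c2ccc(OC)c(OC)c2)cc1=O | intermediate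
13 | racemic 2-(benzyloxy)-3,4-dimethoxy-4-[6-(3,4-dimethoxyphenyl)-4-oxo-4H-pyran-3-yl]cyclobut-2-en-1-one | O=C1C(OCc2ccccc2)=C(OC)C1(OC)c1coc(-c2ccc(OC)c(OC)c2)cc1=O | intermediate
14 | (Z)-dienylketene: 2-(benzyloxy)-3,4-dimethoxy-4-[6-(3,4-dimethoxyphenyl)-4-oxo-4H-pyran-3-yl]buta-1,3-dien-1-one, ketenyl and pyranonyl groups cis | O=C=C(OCc1ccccc1)/C(OC)=C(OC)\c1coc(-c2ccc(OC)c(OC)c2)cc1=O | intermediate (not isolated)
15 | racemic 7-(benzyloxy)-5,6-dimethoxy-2-(3,4-dimethoxyphenyl)-8aH-chromene-4,8-dione | COc1ccc(C2=CC(=O)C3=C(OC)C(OC)=C(OCc4ccccc4)C(=O)C3O2)cc1OC | intermediate (not isolated)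
16 | 7-(benzyloxy)-8-hydroxy-5,6-dimethoxy-2-(3,4-dimethoxyphenyl)-4H-chromen-4-one | COc1ccc(-c2cc(=O)c3c(OC)c(OC)c(OCc4ccccc4)c(O)c3o2)cc1OC | intermediate
17 | 7-(benzyloxy)-5,6,8-trimethoxy-2-(3,4-dimethoxyphenyl)-4H-chromen-4-one | COc1ccc(-c2cc(=O)c3c(OC)c(OC)c(OCc4ccccc4)c(OC)c3o2)cc1OC | intermediate
18 | 7-hydroxy-5,6,8-trimethoxy-2-(3,4-dimethoxyphenyl)-4H-chromen-4-one | COc1ccc(-c2cc(=O)c3c(OC)c(OC)c(O)c(OC)c3o2)cc1OC | target

**Step count**
Total steps: 9. Longest linear sequence: 8 steps (steps 1, 2, 4, 5, 6, 7, 8, 9); the squarate branch (step 3) joins at step 4.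

**Steps most likely to fail**

1. Step 7. The 6π closure may lose out to other fates of the dienylketene, such as attack by the pyranone carbonyl oxygen or dimerisation, because closure interrupts the cross-conjugation of the pyranone. Fallback, setting out from 9 and coming back at 16: ring C is carried through the ring expansion at the flavanone oxidation level, where the reacting C5=C6 bond is a plain vinylogous-ester alkene, and the flavone double bond is introduced afterwards.
 - 3,4-Dimethoxybenzaldehyde and (E)-1-methoxy-3-(trimethylsilyloxy)buta-1,3-diene (ZnCl2, THF; then CF3CO2H) should give, by hetero-Diels–Alder reaction, racemic 2-(3,4-dimethoxyphenyl)-2,3-dihydro-4H-pyran-4-one F1.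
 - α-Iodination (I2, pyridine, CH2Cl2) should give racemic 2-(3,4-dimethoxyphenyl)-5-iodo-2,3-dihydro-4H-pyran-4-one F2.
 - Iodine–magnesium exchange (iPrMgCl·LiCl, THF, −78 °C) and addition to 9 should give 2,3-bis(benzyloxy)-4-[2-(3,4-dimethoxyphenyl)-4-oxo-3,4-dihydro-2H-pyran-5-yl]-4-hydroxycyclobut-2-en-1-one F3 as a mixture of diastereomers.
 - MeI and Ag2O should give 2,3-bis(benzyloxy)-4-[2-(3,4-dimethoxyphenyl)-4-oxo-3,4-dihydro-2H-pyran-5-yl]-4-methoxycyclobut-2-en-1-one F4.
 - NaOMe in MeOH should give 2-(benzyloxy)-4-[2-(3,4-dimethoxyphenyl)-4-oxo-3,4-dihydro-2H-pyran-5-yl]-3,4-dimethoxycyclobut-2-en-1-one F5.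
 - Thermolysis in toluene should give racemic 7-(benzyloxy)-8-hydroxy-5,6-dimethoxy-2-(3,4-dimethoxyphenyl)chroman-4-one F6, and dehydrogenation with I2 (cat.) in DMSO at 120 °C should give 16.

2. Step 6. Methoxide may attack the cyclobutenone carbonyl (ring cleavage) or the pyranone CH next to the ring oxygen instead of exchanging cleanly at C3. Fallback, setting out from 12 and coming back at 17: the exchange is omitted and positions 6 and 7 are told apart after ring A exists, by phenol acidity.
 - Thermolysis of 12 (toluene, 110 °C) should give 6,7-bis(benzyloxy)-8-hydroxy-5-methoxy-2-(3,4-dimethoxyphenyl)-4H-chromen-4-one F7.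
 - MeI and K2CO3 should give 6,7-bis(benzyloxy)-5,8-dimethoxy-2-(3,4-dimethoxyphenyl)-4H-chromen-4-one F8.
 - Hydrogenolysis (H2, Pd/C) should give 6,7-dihydroxy-5,8-dimethoxy-2-(3,4-dimethoxyphenyl)-4H-chromen-4-one F9.
 - The 7-OH, para to the C4 carbonyl and the more acidic of the two, should be benzylated selectively with one equivalent of benzyl bromide and KHCO3 in DMF to give 7-(benzyloxy)-6-hydroxy-5,8-dimethoxy-2-(3,4-dimethoxyphenyl)-4H-chromen-4-one F10.
 - Methylation of the remaining 6-OH (MeI, K2CO3) gives 17.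

3. Step 4. The pyranonylmagnesium species may lose the ring oxygen by β-elimination (ring fragmentation to an ynone), or the isopropyl Grignard may add to the pyranone before the exchange is complete. Fallback, setting out from 6 and coming back at 11: no preformed Grignard is used. 6 and 9 are combined directly with CrCl2 (excess) and NiCl2 (cat.) in DMF at rt (Nozaki–Hiyama–Kishi coupling). Zerovalent nickel inserts into the C–I bond, the alkenyl group passes to trivalent chromium, and the non-basic alkenylchromium species, which tolerates carbonyl groups and is not prone to β-alkoxide loss, adds to the strained squarate carbonyl to give 11 directly.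

**Further compounds**
F1 | step 7 | racemic 2-(3,4-dimethoxyphenyl)-2,3-dihydro-4H-pyran-4-one | COc1ccc(C2CC(=O)C=CO2)cc1OC
F2 | step 7 | racemic 2-(3,4-dimethoxyphenyl)-5-iodo-2,3-dihydro-4H-pyran-4-one | COc1ccc(C2CC(=O)C(I)=CO2)cc1OC
F3 | step 7 | 2,3-bis(benzyloxy)-4-[2-(3,4-dimethoxyphenyl)-4-oxo-3,4-dihydro-2H-pyran-5-yl]-4-hydroxycyclobut-2-en-1-one (mixture of diastereomers) | O=C1C(OCc2ccccc2)=C(OCc2ccccc2)C1(O)C1=COC(c2ccc(OC)c(OC)c2)CC1=O
F4 | step 7 | 2,3-bis(benzyloxy)-4-[2-(3,4-dimethoxyphenyl)-4-oxo-3,4-dihydro-2H-pyran-5-yl]-4-methoxycyclobut-2-en-1-one (mixture of diastereomers) | O=C1C(OCc2ccccc2)=C(OCc2ccccc2)C1(OC)C1=COC(c2ccc(OC)c(OC)c2)CC1=O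
F5 | step 7 | 2-(benzyloxy)-4-[2-(3,4-dimethoxyphenyl)-4-oxo-3,4-dihydro-2H-pyran-5-yl]-3,4-dimethoxycyclobut-2-en-1-one (mixture of diastereomers) | O=C1C(OCc2ccccc2)=C(OC)C1(OC)C1=COC(c2ccc(OC)c(OC)c2)CC1=O
F6 | step 7 | racemic 7-(benzyloxy)-8-hydroxy-5,6-dimethoxy-2-(3,4-dimethoxyphenyl)chroman-4-one | COc1ccc(C2CC(=O)c3c(OC)c(OC)c(OCc4ccccc4)c(O)c3O2)cc1OC
F7 | step 6 | 6,7-bis(benzyloxy)-8-hydroxy-5-methoxy-2-(3,4-dimethoxyphenyl)-4H-chromen-4-one | COc1ccc(-c2cc(=O)c3c(OC)c(OCc4ccccc4)c(OCc4ccccc4)c(O)c3o2)cc1OC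
F8 | step 6 | 6,7-bis(benzyloxy)-5,8-dimethoxy-2-(3,4-dimethoxyphenyl)-4H-chromen-4-one | COc1ccc(-c2cc(=O)c3c(OC)c(OCc4ccccc4)c(OCc4ccccc4)c(OC)c3o2)cc1OC
F9 | step 6 | 6,7-dihydroxy-5,8-dimethoxy-2-(3,4-dimethoxyphenyl)-4H-chromen-4-one | COc1ccc(-c2cc(=O)c3c(OC)c(O)c(O)c(OC)c3o2)cc1OC
F10 | step 6 | 7-(benzyloxy)-6-hydroxy-5,8-dimethoxy-2-(3,4-dimethoxyphenyl)-4H-chromen-4-one | COc1ccc(-c2cc(=O)c3c(OC)c(O)c(OCc4ccccc4)c(OC)c3o2)cc1OC
F0 | step 4 | none | none
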